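The ring is numbered C1 (bears the side chain), C2 (OAc), C3 (OAng), C4 (Me, OH), C5 (Cl), C6. The side chain is C7(=C14H2), C8 (OAng), C9 and the C10–C11 epoxide. The all-cis C1–C2–C3 triad next to the trans-diaxial C4/C5 chlorohydrin is the imprint of an endo Diels–Alder cyclohexene. The C2 acetate and the C7=C14 unit are both latent acetyl groups. One catalytic enantioselective cycloaddition of acyclic (Z)-hex-3-ene-2,5-dione with the silyl dienol ether of tiglaldehyde therefore forms C1–C6 and C2–C3 and sets three stereocentres. Chloroketalisation then tells the two acetyls apart. One becomes the acetate by Baeyer–Villiger oxidation, the other an enol triflate for Nozaki–Hiyama–Kishi coupling.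

Key step: step 3

Assumption: the sense of induction of the (R)-sulfonamide ligand (step 10) is taken from the accepted transition-state models. The enantiomer of the oxazaborolidinium catalyst (step 3) is chosen to deliver 5 as drawn. Both exist in either enantiomeric form, so the drawn series stays accessible.

Step 1
Reactants: 1 2,5-dimethylfuran
Product: 2 (Z)-hex-3-ene-2,5-dione
Conditions: mCPBA (1.0 equiv), CH2Cl2, 0 °C, dark
Reagents that add atoms: mCPBA, O=C(OO)c1cccc(Cl)c1
Why: Oxidative furan ring opening (peracid epoxidation of the electron-rich furan, then spontaneous cleavage) should give the enedione with the Z geometry imposed by the ring.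

Step 2
Reactants: 3 (E)-2-methylbut-2-enal (tiglaldehyde)
Product: 4 tert-butyl(dimethyl){[(1E)-2-methylbuta-1,3-dien-1-yl]oxy}silane
Conditions: TBSOTf, Et3N, Et2O, 0 °C to rt
Reagents that add atoms: TBSOTf, CC(C)(C)[Si](C)(C)OS(=O)(=O)C(F)(F)F
Why: Soft enolisation (O-silylation of the enal and γ-deprotonation by the amine) of the preferred s-trans conformer should give the (1E)-silyl dienol ether.

Step 3
Reactants: 2 (Z)-hex-3-ene-2,5-dione; 4 tert-butyl(dimethyl){[(1E)-2-methylbuta-1,3-dien-1-yl]oxy}silane
Product: 5 all-cis diketone 1,1'-[(1S,2S,3S)-3-(tert-butyldimethylsilyloxy)-4-methylcyclohex-4-ene-1,2-diyl]diethanone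
Conditions: 3,3-diphenyl-1-(2-methylphenyl)tetrahydro-1H,3H-pyrrolo[1,2-c][1,3,2]oxazaborole (20 mol %, enantiomer selected for the (1S,2S,3S) product), HN(SO2CF3)2 (17 mol %), CH2Cl2, −78 °C
Reagents that add atoms: none
Why: The protonated oxazaborolidine binds one of the two equivalent acetyl oxygens of 2, and a concerted asynchronous [4+2] cycloaddition follows, in which the CH2 terminus of 4 (future C6, largest HOMO coefficient) bonds to the β-carbon of the bound enone (future C1) slightly ahead of the C3–C2 bond. The closest known reaction type is the oxazaborolidinium-catalysed enantioselective Diels–Alder reaction of quinones and maleimides, that is of symmetric cis-dicarbonyl dienophiles, with unsymmetrical dienes. The only ring closed is the cyclohexene (ring A), by an intermolecular suprafacial–suprafacial 4π+2π closure. C1 and C2 become cis because the Z geometry of 2 is transferred suprafacially, C3 becomes cis to C2 through the E geometry of 4 combined with the endo placement of both acetyl groups, and the absolute sense comes from the catalyst shielding one face of the bound enone. Because 2 is symmetric no constitutional regioisomer can arise, but the orientation of 4 relative to the bound carbonyl translates directly into enantiomeric purity, and the strongly directing silyloxy group, which overrides the C4 methyl, secures it. The Z integrity of 2 is protected by the low temperature and the non-nucleophilic counterion.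

Step 4
Reactants: 5 all-cis diketone
Product: 6 bridged chloro methyl ketal 1-[4-chloro-8-(tert-butyldimethylsilyloxy)-7-methoxy-5,7-dimethyl-6-oxabicyclo[3.2.1]octan-2-yl]ethanone (route locants: C5–Cl axial and anti to the C4–O bridge that joins C4 to the former C2 acetyl carbon; ketal carbon as either epimer, of no consequence)
Conditions: NCS (1.05 equiv), Ph3P=S (5 mol %), MeOH (10 equiv), CH2Cl2, −20 °C to rt, dark
Reagents that add atoms: N-chlorosuccinimide, O=C1CCC(=O)N1Cl; methanol, CO
Why: In this halocyclisation (chloroketalisation, the ketone counterpart of halolactonisation) the chloronium ion forms on the face anti to the three cis substituents, the axial C2 acetyl oxygen opens it 5-exo at the tertiary C4, and methanol traps the oxocarbenium ion, which sets C4 and C5 trans-diaxially, masks only the C2 acetyl and protects the tertiary oxygen.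

Step 5
Reactants: 6 bridged chloro methyl ketal
Product: 8 enol triflate of 6 (C7(OTf)=C14H2 on C1), via potassium enolate 7 (not isolated)
Conditions: KN(SiMe3)2 (1.1 equiv), THF, −78 °C; then PhN(SO2CF3)2, −78 to −20 °C
Reagents that add atoms: N-phenylbis(trifluoromethanesulfonimide), O=S(=O)(N(c1ccccc1)S(=O)(=O)C(F)(F)F)C(F)(F)F; KN(SiMe3)2, C[Si](C)(C)[N-][Si](C)(C)C.[K+] (potassium, in 7 only)
Why: Kinetic enolate formation at the methyl group of the only free ketone followed by O-sulfonylation (enol triflate synthesis) should be clean because the ketal removes both the aldol partner and the alkoxide that could displace chloride, and C1 is not touched.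

Step 6
Reactants: 8 enol triflate of 6
Product: 9 enol triflate hydroxy ketone (C3–OH, C4–OH, C5–Cl, C2 acetyl; drawn in the open form, a ring–chain tautomer of the C4–O hemiketal)
Conditions: 48 % aq HF, MeCN, 0 °C to rt
Reagents that add atoms: water, O
Why: Acidic ketal hydrolysis and fluoride-driven desilylation take place in one operation, under conditions that leave the enol triflate, the chloride and all stereocentres unchanged.

Step 7
Reactants: 9 enol triflate hydroxy ketone
Product: 10 enol triflate acetate (C2–OAc, C3–OH, C4–OH, C5–Cl)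
Conditions: mCPBA (3 equiv), CF3CO2H (1 equiv), CH2Cl2, 0 °C to rt
Reagents that add atoms: mCPBA, O=C(OO)c1cccc(Cl)c1
Why: In the Baeyer–Villiger oxidation the secondary C2 migrates in preference to methyl with retention, so the C2–C bond carried from step 3 becomes the C2–O bond of the acetate, while the electron-poor enol triflate resists epoxidation.

Step 8
Reactants: 11 4-methylpent-3-en-1-ol
Product: 12 2-[(2S)-3,3-dimethyloxiran-2-yl]ethanol
Conditions: 1,2:4,5-di-O-isopropylidene-β-L-erythro-2,3-hexodiulo-2,6-pyranose (30 mol %), KHSO5 (as 2KHSO5·KHSO4·K2SO4), K2CO3, Bu4NHSO4 (cat.), MeCN/(MeO)2CH2, aq Na2B4O7/Na2EDTA buffer, 0 °C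
Reagents that add atoms: potassium peroxymonosulfate, [K+].[O-]S(=O)(=O)OO
Why: In the Shi asymmetric epoxidation the dioxirane of the L-fructose-derived ketone transfers oxygen to the trisubstituted alkene through the spiro transition state, which sets C10 as S.

Step 9
Reactants: 12 2-[(2S)-3,3-dimethyloxiran-2-yl]ethanol
Product: 13 [(2S)-3,3-dimethyloxiran-2-yl]acetaldehyde
Conditions: Dess–Martin periodinane, NaHCO3, CH2Cl2, 0 °C
Reagents that add atoms: none
Why: The buffered Dess–Martin oxidation is neutral enough to avoid β-elimination of the epoxide and does not touch C10.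

Step 10
Reactants: 10 enol triflate acetate; 13 [(2S)-3,3-dimethyloxiran-2-yl]acetaldehyde
Product: 14 (8S)-allylic alcohol (C2–OAc; free C3–OH, C4–OH and C8–OH; C5–Cl; C10–C11 epoxide)
Conditions: CrCl2 (4 equiv), (R)-N-[2-(4-isopropyl-4,5-dihydro-1,3-oxazol-2-yl)-6-methylphenyl]methanesulfonamide (4.4 equiv), Et3N (4.4 equiv), NiCl2 (cat.), THF, rt
Reagents that add atoms: none
Why: In the Nozaki–Hiyama–Kishi coupling nickel inserts into the C–OTf bond, the alkenyl group passes to trivalent chromium and adds chemoselectively to the aldehyde, and the chiral sulfonamide on chromium directs attack to the Re face to set C8 as S.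

Step 11
Reactants: 14 (8S)-allylic alcohol; 15 angelic acid ((Z)-2-methylbut-2-enoic acid)
Product: 17 target CNP0313121.1, via mixed anhydride 16 (not isolated)
Conditions: 15 (6 equiv), 2,4,6-trichlorobenzoyl chloride, Et3N, toluene, rt, ammonium salt filtered off; then 14, toluene, 75 °C
Reagents that add atoms: 2,4,6-trichlorobenzoyl chloride, O=C(Cl)c1c(Cl)cc(Cl)cc1Cl (its acyl group stays in 16 only)
Why: The Yamaguchi-type mixed-anhydride esterification without a nucleophilic catalyst should acylate both secondary alcohols (C3, C8), spare the tertiary C4–OH and keep the Z geometry of the angelate.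

Compound list
1 | 2,5-dimethylfuran | Cc1ccc(C)o1 | starting material
2 | (Z)-hex-3-ene-2,5-dione | CC(=O)/C=C\C(C)=O | intermediate
3 | (E)-2-methylbut-2-enal (tiglaldehyde) | C/C=C(\C)C=O | starting material
4 | tert-butyl(dimethyl){[(1E)-2-methylbuta-1,3-dien-1-yl]oxy}silane | C=C/C(C)=C/O[Si](C)(C)C(C)(C)C | intermediate
5 | 1,1'-[(1S,2S,3S)-3-(tert-butyldimethylsilyloxy)-4-methylcyclohex-4-ene-1,2-diyl]diethanone | CC(=O)[C@H]1CC=C(C)[C@@H](O[Si](C)(C)C(C)(C)C)[C@H]1C(C)=O | intermediate
6 | bridged chloro methyl ketal (6-oxabicyclo[3.2.1]octane, ketal carbon undefined) | CC(=O)[C@H]1C[C@H](Cl)[C@@](C)(O2)[C@@H](O[Si](C)(C)C(C)(C)C)[C@H]1C2(C)OC | intermediate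
7 | potassium enolate of 6 | C=C([O-])[C@H]1C[C@H](Cl)[C@@](C)(O2)[C@@H](O[Si](C)(C)C(C)(C)C)[C@H]1C2(C)OC.[K+] | intermediate
8 | enol triflate of 6 | C=C(OS(=O)(=O)C(F)(F)F)[C@H]1C[C@H](Cl)[C@@](C)(O2)[C@@H](O[Si](C)(C)C(C)(C)C)[C@H]1C2(C)OC | intermediate
9 | enol triflate hydroxy ketone | C=C(OS(=O)(=O)C(F)(F)F)[C@H]1C[C@H](Cl)[C@@](C)(O)[C@@H](O)[C@H]1C(C)=O | intermediate
10 | enol triflate acetate | C=C(OS(=O)(=O)C(F)(F)F)[C@H]1C[C@H](Cl)[C@@](C)(O)[C@@H](O)[C@H]1OC(C)=O | intermediate
11 | 4-methylpent-3-en-1-ol | CC(C)=CCCO | starting material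
12 | 2-[(2S)-3,3-dimethyloxiran-2-yl]ethanol | OCC[C@@H]1OC1(C)C | intermediate
13 | [(2S)-3,3-dimethyloxiran-2-yl]acetaldehyde | O=CC[C@@H]1OC1(C)C | intermediate
14 | (8S)-allylic alcohol | C=C([C@H](C[C@@H]1OC1(C)C)O)[C@H]1C[C@H](Cl)[C@@](C)(O)[C@@H](O)[C@H]1OC(C)=O | intermediate
15 | angelic acid | OC(=O)/C(C)=C\C | starting material
16 | angelic 2,4,6-trichlorobenzoic anhydride | O=C(OC(=O)/C(C)=C\C)c1c(Cl)cc(Cl)cc1Cl | intermediate
17 | CNP0313121.1 (route locants 1R,2S,3S,4S,5S,8S,10S) | C=C([C@H](C[C@@H]1OC1(C)C)OC(=O)/C(C)=C\C)[C@H]1C[C@H](Cl)[C@@](C)(O)[C@@H](OC(=O)/C(C)=C\C)[C@H]1OC(C)=O | target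

Total step count: 11. Longest linear sequence: 8 steps (2, 3, 4, 5, 6, 7, 10, 11).

Steps most likely to fail

Step 3. The dienophile may isomerise from Z to E under the acid catalyst, or an achiral silyl-transfer background reaction may erode the facial and orientational selectivity. The fallback replaces catalyst control by an auxiliary on the diene oxygen; with the symmetric dienophile only the diene face then matters. It sets out from 3 and 2. Tiglaldehyde is deprotonated (KN(SiMe3)2, THF, −78 °C) and O-acylated with (S)-O-methylmandeloyl chloride to give the dienyl (S)-O-methylmandelate F1. F1 is heated with 2 in toluene at 60 °C without any acid to give the all-cis mandelate adduct F2. Neutral transesterification ((ClBu2Sn)2O cat., MeOH, toluene) frees the hydroxy diketone F3. TBSOTf with 2,6-lutidine then returns to the route at 5.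

Step 4. Ene-type allylic chlorination of the trisubstituted alkene, or capture of the chloronium ion at C4 by methanol instead of the acetyl oxygen, may compete. The fallback uses the more reliable bromocyclisation and exchanges the halogen later through an epoxide, with double inversion at C5. It sets out from 5.
- NBS in MeOH/CH2Cl2 gives the bromo ketal F4.
- KN(SiMe3)2 and then PhN(SO2CF3)2 give the bromo ketal enol triflate F5.
- Aqueous HF in MeCN gives the bromohydrin hydroxy ketone F6.
- K2CO3 in MeCN closes the epoxide on the face syn to the C1–C3 substituents, giving F7.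
- Li2CuCl4 in THF opens F7 trans-diaxially at the secondary C5 (Fürst–Plattner rule), which returns to the route at 9.

Step 10. The facial selectivity at the aldehyde may be poor, and the aldehyde may be consumed by β-elimination of the epoxide. The fallback gives up stereocontrol in the C–C coupling and sets C8 by reagent-controlled reduction instead. It sets out from 10 and 13. Ligand-free coupling (CrCl2, NiCl2 cat., DMF) gives 14 together with its (8R)-epimer F8. MnO2 in CH2Cl2 oxidises only the allylic C8 alcohol of both to the enone F9. Corey–Bakshi–Shibata reduction with (R)-1-methyl-3,3-diphenyltetrahydro-1H,3H-pyrrolo[1,2-c][1,3,2]oxazaborole and catecholborane at −78 °C, with the alkenyl group as the large substituent, returns to the route at 14.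

Further compounds
F1 | step 3 | (1E)-2-methylbuta-1,3-dien-1-yl (2S)-2-methoxy-2-phenylacetate | C=C/C(C)=C/OC(=O)[C@@H](OC)c1ccccc1
F2 | step 3 | all-cis Diels–Alder adduct carrying the (S)-O-methylmandelate at C3 | CC(=O)[C@H]1CC=C(C)[C@@H](OC(=O)[C@@H](OC)c2ccccc2)[C@H]1C(C)=O
F3 | step 3 | 1,1'-[(1S,2S,3S)-3-hydroxy-4-methylcyclohex-4-ene-1,2-diyl]diethanone | CC(=O)[C@H]1CC=C(C)[C@@H](O)[C@H]1C(C)=O
F4 | step 4 | bridged bromo methyl ketal | CC(=O)[C@H]1C[C@H](Br)[C@@](C)(O2)[C@@H](O[Si](C)(C)C(C)(C)C)[C@H]1C2(C)OC
F5 | step 4 | enol triflate of the bromo ketal | C=C(OS(=O)(=O)C(F)(F)F)[C@H]1C[C@H](Br)[C@@](C)(O2)[C@@H](O[Si](C)(C)C(C)(C)C)[C@H]1C2(C)OC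
F6 | step 4 | bromohydrin hydroxy ketone enol triflate | C=C(OS(=O)(=O)C(F)(F)F)[C@H]1C[C@H](Br)[C@@](C)(O)[C@@H](O)[C@H]1C(C)=O
F7 | step 4 | C4–C5 epoxide syn to the C1–C3 substituents | C=C(OS(=O)(=O)C(F)(F)F)[C@H]1C[C@H]2O[C@@]2(C)[C@@H](O)[C@H]1C(C)=O
F8 | step 10 | (8R)-epimer of 14 | C=C([C@@H](C[C@@H]1OC1(C)C)O)[C@H]1C[C@H](Cl)[C@@](C)(O)[C@@H](O)[C@H]1OC(C)=O
F9 | step 10 | C8 enone | C=C(C(=O)C[C@@H]1OC1(C)C)[C@H]1C[C@H](Cl)[C@@](C)(O)[C@@H](O)[C@H]1OC(C)=O
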